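**Retrosynthetic overview**

1. Target 18 ⇐ penta-O-benzyl ether 17 by global hydrogenolysis; the ester, both stereocentres and the whole skeleton are already in place in 17.
2. 17 ⇐ 15: the pyran ring is made last, by ring expansion of a 2,3-dihydrobenzofuran. The furan oxygen O1 moves from furan C2 to the exocyclic benzylic carbon while the 4-(benzyloxy)benzoyloxy group moves the opposite way (formal dyotropic 1,2-exchange, double inversion). This one step makes the O1–C2 bond, places the ester on C3 and fixes both stereocentres.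
3. Enabling feature: in 15 the furan O1 lies antiperiplanar, across the C2(furan)–CH(exocyclic) bond, to an ionisable benzylic C–O(acyl) bond whose carbon carries the 3,4-dioxygenated B ring. O1 can therefore bridge to a three-membered oxonium fused to the five-membered ring, and the carboxylate returns at furan C2.
4. 15 ⇐ cis-epoxide 11 (desilylative 5-exo-tet phenoxide opening, then O-acylation) ⇐ Z-alkene 10 (catalytic asymmetric epoxidation, the only source of chirality) ⇐ alkyne 9 ⇐ aldehyde 3 + alkyne 6.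
5. Ring order: A and B benzene rings are bought; oxirane (step 7) → dihydrofuran ring (step 8) → pyran ring (step 9).

Key step: step 9

Assumption: the facial sense of the (S,S)-(salen)Mn catalyst is taken over from cis-β-methylstyrene and indene (aryl-bearing epoxide carbon S); if it proves opposite for 10, the (R,R)-catalyst is used instead.

**Route**

Step 1
Reactants: 1 2,4,6-trihydroxybenzaldehyde
Product: 2 2,4-bis(benzyloxy)-6-hydroxybenzaldehyde
Conditions: BnBr (2.05 equiv), K2CO3 (2.1 equiv), DMF, 0 °C → rt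
Reagents that add atoms: benzyl bromide, BrCc1ccccc1
Why: Williamson etherification: the 4-OH and one 2-OH are alkylated, whereas the last OH, hydrogen-bonded to the formyl group, is the least nucleophilic and should remain free.

Step 2
Reactants: 2 2,4-bis(benzyloxy)-6-hydroxybenzaldehyde
Product: 3 2,4-bis(benzyloxy)-6-[(triisopropylsilyl)oxy]benzaldehyde
Conditions: TIPSOTf (1.3 equiv), 2,6-lutidine (2 equiv), CH2Cl2, 0 °C
Reagents that add atoms: triisopropylsilyl trifluoromethanesulfonate, CC(C)[Si](OS(=O)(=O)C(F)(F)F)(C(C)C)C(C)C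
Why: Silylation of the chelated phenol with the reactive silyl triflate; the bulky TIPS ether should resist O→O silyl migration in step 4 and the acid of step 5, and is cleaved by fluoride in step 8.

Step 3
Reactants: 4 3,4-bis(benzyloxy)benzaldehyde
Product: 6 1,2-bis(benzyloxy)-4-ethynylbenzene, via diazoalkene 5 (not isolated)
Conditions: dimethyl (1-diazo-2-oxopropyl)phosphonate (1.2 equiv), K2CO3 (2 equiv), MeOH/THF, rt
Reagents that add atoms: dimethyl (1-diazo-2-oxopropyl)phosphonate (Ohira–Bestmann reagent), CC(=O)C(=[N+]=[N-])P(=O)(OC)OC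
Why: Seyferth–Gilbert homologation with the Ohira–Bestmann reagent converts the aryl aldehyde into the terminal alkyne under mild base that leaves the benzyl ethers untouched.

Step 4
Reactants: 6 1,2-bis(benzyloxy)-4-ethynylbenzene; 3 2,4-bis(benzyloxy)-6-[(triisopropylsilyl)oxy]benzaldehyde
Product: 8 rac-1-{2,4-bis(benzyloxy)-6-[(triisopropylsilyl)oxy]phenyl}-3-[3,4-bis(benzyloxy)phenyl]prop-2-yn-1-ol, via lithium acetylide 7 (not isolated)
Conditions: n-BuLi (1.05 equiv), THF, −78 °C; then 3, −78 → −40 °C; H2O quench at −40 °C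
Reagents that add atoms: none
Why: 1,2-Addition of a lithium acetylide to an aldehyde; the new carbinol centre is formed as a racemate on purpose because step 5 removes it.

Step 5
Reactants: 8 rac-1-{2,4-bis(benzyloxy)-6-[(triisopropylsilyl)oxy]phenyl}-3-[3,4-bis(benzyloxy)phenyl]prop-2-yn-1-ol
Product: 9 {3,5-bis(benzyloxy)-2-[3-(3,4-bis(benzyloxy)phenyl)prop-2-yn-1-yl]phenoxy}triisopropylsilane
Conditions: Et3SiH (3 equiv), TFA (5 equiv), CH2Cl2, −40 °C
Reagents that add atoms: none
Why: Ionic hydrogenation: the carbinol, doubly activated by the trioxygenated ring and the alkyne, ionises under acid and the propargylic cation is reduced by the silane at the benzylic carbon, which keeps the alkyne.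

Step 6
Reactants: 9 {3,5-bis(benzyloxy)-2-[3-(3,4-bis(benzyloxy)phenyl)prop-2-yn-1-yl]phenoxy}triisopropylsilane
Product: 10 {3,5-bis(benzyloxy)-2-[(2Z)-3-(3,4-bis(benzyloxy)phenyl)prop-2-en-1-yl]phenoxy}triisopropylsilane
Conditions: H2 (1 atm), Lindlar catalyst, quinoline, EtOAc, rt
Reagents that add atoms: none
Why: Lindlar semi-hydrogenation (syn addition of H2 on the poisoned Pd surface) should give the Z-alkene and spare the benzyl ethers and the silyl ether.

Step 7
Reactants: 10 {3,5-bis(benzyloxy)-2-[(2Z)-3-(3,4-bis(benzyloxy)phenyl)prop-2-en-1-yl]phenoxy}triisopropylsilane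
Product: 11 [3,5-bis(benzyloxy)-2-({(2R,3S)-3-[3,4-bis(benzyloxy)phenyl]oxiran-2-yl}methyl)phenoxy]triisopropylsilane
Conditions: (S,S)-Jacobsen (salen)Mn(III)Cl catalyst (5 mol%), mCPBA (2 equiv), NMO (5 equiv), CH2Cl2, −78 °C; filtration through Et3N-deactivated silica
Reagents that add atoms: 3-chloroperoxybenzoic acid (mCPBA), OOC(=O)c1cccc(Cl)c1
Why: Jacobsen–Katsuki epoxidation of a cis-disubstituted, aryl-conjugated alkene, the best substrate class for (salen)Mn catalysts; the catalyst selects the alkene face and thereby sets both epoxide carbons (the only external source of chirality in the route), low temperature suppressing leakage to the trans-epoxide.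

Step 8
Reactants: 11 [3,5-bis(benzyloxy)-2-({(2R,3S)-3-[3,4-bis(benzyloxy)phenyl]oxiran-2-yl}methyl)phenoxy]triisopropylsilane; 12 4-(benzyloxy)benzoyl chloride
Product: 15 (S)-[(2S)-4,6-bis(benzyloxy)-2,3-dihydro-1-benzofuran-2-yl][3,4-bis(benzyloxy)phenyl]methyl 4-(benzyloxy)benzoate, via phenoxide 13 (not isolated), via alkoxide 14 (not isolated)
Conditions: TBAF (1.1 equiv), THF, 0 °C; then 12 (1.5 equiv), DMAP (cat.), 0 °C → rt
Reagents that add atoms: none
Why: Fluoride cleaves the aryl silyl ether and the phenoxide opens the epoxide by 5-exo-tet SN2 attack at the non-benzylic carbon (inversion, R→S at what becomes furan C2) while the benzylic C–O bond is untouched (S retained); the resulting alkoxide is O-acylated with retention.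

Step 9
Reactants: 15 (S)-[(2S)-4,6-bis(benzyloxy)-2,3-dihydro-1-benzofuran-2-yl][3,4-bis(benzyloxy)phenyl]methyl 4-(benzyloxy)benzoate
Product: 17 (2R,3R)-5,7-bis(benzyloxy)-2-[3,4-bis(benzyloxy)phenyl]-3,4-dihydro-2H-chromen-3-yl 4-(benzyloxy)benzoate, via oxonium ion pair 16 (not isolated)
Conditions: Zn(OTf)2 (20 mol%), 2,6-di-tert-butyl-4-methylpyridine (20 mol%), CH2Cl2 (0.01 M), −20 °C → rt
Reagents that add atoms: none
Why: Proposed new method: Zn(II) binds the carbonyl of the benzylic 4-(benzyloxy)benzoate and the benzylic C–O bond ionises with anchimeric help of the antiperiplanar furan oxygen O1 (inversion at the benzylic carbon) to give the cis-bridged oxonium/zinc carboxylate ion pair 16, which collapses by SN2 return of the carboxylate at the former furan C2 (inversion, cleavage of the O1–C2(furan) bond), a formal dyotropic 1,2-exchange of O1 and the acyloxy group that turns the five-membered ring into the pyran ring. The closest known reaction types are the Zn(OAc)2-mediated ring expansion of (tetrahydrofuran-2-yl)methyl sulfonates to 3-acyloxytetrahydropyrans through bicyclic oxonium ions, the acid-induced rearrangement of 2-(1-hydroxyalkyl)-2,3-dihydrobenzofurans to chroman-3-ols, the solvolytic ring contraction of flavan-3-yl sulfonates (the same oxonium ion, crossed in the opposite direction) and Lewis-acid-promoted dyotropic ring expansions of β-lactones; new is the use of the ester as both leaving group and returning nucleophile at an aryl carbinol. Mode of closure: the pyran ring closes by 3-exo-tet attack of O1 on the benzylic carbon followed by endo opening of the oxonium ring at furan C2 (net 1,2-shift of O1, 5→6 ring expansion). Stereocontrol: both centres are dictated by the substrate through double inversion, (S)-benzylic carbon → C2 (R) and (S)-furan C2 → C3 (R), so that the threo ester can only give the 2,3-cis chroman. The selectivities needed are return at the ring carbon and not at the benzylic carbon, secured because return at the benzylic carbon merely regenerates 15 whereas ester 17 has no ionisable C–O bond left (the six-membered isomer is the sink), and bridging that outpaces formation of a free benzylic cation, secured by the inductive brake of the β-aryloxy oxygen, the tight zinc carboxylate ion pair in a non-polar medium, low temperature, high dilution and a hindered base that removes adventitious acid.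

Step 10
Reactants: 17 (2R,3R)-5,7-bis(benzyloxy)-2-[3,4-bis(benzyloxy)phenyl]-3,4-dihydro-2H-chromen-3-yl 4-(benzyloxy)benzoate
Product: 18 (2R,3R)-2-(3,4-dihydroxyphenyl)-5,7-dihydroxy-3,4-dihydro-2H-chromen-3-yl 4-hydroxybenzoate (epicatechin 3-O-p-hydroxybenzoate)
Conditions: H2 (1 atm), 20% Pd(OH)2/C, THF/MeOH (1:1), rt
Reagents that add atoms: none
Why: Hydrogenolysis of the five benzyl ethers over Pearlman's catalyst; the C3 alkyl benzoate and the two stereocentres are not affected under these neutral conditions.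

**Compound list**

1 | 2,4,6-trihydroxybenzaldehyde | O=Cc1c(O)cc(O)cc1O | starting material
2 | 2,4-bis(benzyloxy)-6-hydroxybenzaldehyde | O=Cc1c(O)cc(OCc2ccccc2)cc1OCc1ccccc1 | intermediate
3 | 2,4-bis(benzyloxy)-6-[(triisopropylsilyl)oxy]benzaldehyde | CC(C)[Si](Oc1cc(OCc2ccccc2)cc(OCc2ccccc2)c1C=O)(C(C)C)C(C)C | intermediate
4 | 3,4-bis(benzyloxy)benzaldehyde | O=Cc1ccc(OCc2ccccc2)c(OCc2ccccc2)c1 | starting material
5 | 1,2-bis(benzyloxy)-4-(2-diazoethenyl)benzene (diazoalkene) | [N-]=[N+]=C=Cc1ccc(OCc2ccccc2)c(OCc2ccccc2)c1 | intermediate (not isolated)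
6 | 1,2-bis(benzyloxy)-4-ethynylbenzene | C#Cc1ccc(OCc2ccccc2)c(OCc2ccccc2)c1 | intermediate
7 | lithium [3,4-bis(benzyloxy)phenyl]acetylide | [Li]C#Cc1ccc(OCc2ccccc2)c(OCc2ccccc2)c1 | intermediate (not isolated)
8 | rac-1-{2,4-bis(benzyloxy)-6-[(triisopropylsilyl)oxy]phenyl}-3-[3,4-bis(benzyloxy)phenyl]prop-2-yn-1-ol | CC(C)[Si](Oc1cc(OCc2ccccc2)cc(OCc2ccccc2)c1C(O)C#Cc1ccc(OCc2ccccc2)c(OCc2ccccc2)c1)(C(C)C)C(C)C | intermediate
9 | {3,5-bis(benzyloxy)-2-[3-(3,4-bis(benzyloxy)phenyl)prop-2-yn-1-yl]phenoxy}triisopropylsilane | CC(C)[Si](Oc1cc(OCc2ccccc2)cc(OCc2ccccc2)c1CC#Cc1ccc(OCc2ccccc2)c(OCc2ccccc2)c1)(C(C)C)C(C)C | intermediate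
10 | {3,5-bis(benzyloxy)-2-[(2Z)-3-(3,4-bis(benzyloxy)phenyl)prop-2-en-1-yl]phenoxy}triisopropylsilane | CC(C)[Si](Oc1cc(OCc2ccccc2)cc(OCc2ccccc2)c1C/C=C\c1ccc(OCc2ccccc2)c(OCc2ccccc2)c1)(C(C)C)C(C)C | intermediate
11 | [3,5-bis(benzyloxy)-2-({(2R,3S)-3-[3,4-bis(benzyloxy)phenyl]oxiran-2-yl}methyl)phenoxy]triisopropylsilane (cis-epoxide) | CC(C)[Si](Oc1cc(OCc2ccccc2)cc(OCc2ccccc2)c1C[C@H]1O[C@H]1c1ccc(OCc2ccccc2)c(OCc2ccccc2)c1)(C(C)C)C(C)C | intermediate
12 | 4-(benzyloxy)benzoyl chloride | O=C(Cl)c1ccc(OCc2ccccc2)cc1 | starting material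
13 | tetrabutylammonium 3,5-bis(benzyloxy)-2-({(2R,3S)-3-[3,4-bis(benzyloxy)phenyl]oxiran-2-yl}methyl)phenoxide | [O-]c1cc(OCc2ccccc2)cc(OCc2ccccc2)c1C[C@H]1O[C@H]1c1ccc(OCc2ccccc2)c(OCc2ccccc2)c1.CCCC[N+](CCCC)(CCCC)CCCC | intermediate (not isolated)
14 | tetrabutylammonium (S)-[(2S)-4,6-bis(benzyloxy)-2,3-dihydro-1-benzofuran-2-yl][3,4-bis(benzyloxy)phenyl]methanolate | [O-][C@@H](c1ccc(OCc2ccccc2)c(OCc2ccccc2)c1)[C@@H]1Cc2c(OCc3ccccc3)cc(OCc3ccccc3)cc2O1.CCCC[N+](CCCC)(CCCC)CCCC | intermediate (not isolated)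
15 | (S)-[(2S)-4,6-bis(benzyloxy)-2,3-dihydro-1-benzofuran-2-yl][3,4-bis(benzyloxy)phenyl]methyl 4-(benzyloxy)benzoate (threo ester) | O=C(O[C@@H](c1ccc(OCc2ccccc2)c(OCc2ccccc2)c1)[C@@H]1Cc2c(OCc3ccccc3)cc(OCc3ccccc3)cc2O1)c1ccc(OCc2ccccc2)cc1 | intermediate
16 | cis-bridged oxonium ion (O1 bonded to the aryl carbon, to furan C2 (S) and to the benzylic carbon (R); benzo-fused 1-oxoniabicyclo[3.1.0]hexane) as ion pair with 4-(benzyloxy)benzoate | [O+]12c3cc(OCc4ccccc4)cc(OCc4ccccc4)c3C[C@H]1[C@H]2c1ccc(OCc2ccccc2)c(OCc2ccccc2)c1.[O-]C(=O)c1ccc(OCc2ccccc2)cc1 | intermediate (not isolated)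
17 | (2R,3R)-5,7-bis(benzyloxy)-2-[3,4-bis(benzyloxy)phenyl]-3,4-dihydro-2H-chromen-3-yl 4-(benzyloxy)benzoate | O=C(O[C@@H]1Cc2c(OCc3ccccc3)cc(OCc3ccccc3)cc2O[C@@H]1c1ccc(OCc2ccccc2)c(OCc2ccccc2)c1)c1ccc(OCc2ccccc2)cc1 | intermediate
18 | (2R,3R)-2-(3,4-dihydroxyphenyl)-5,7-dihydroxy-3,4-dihydro-2H-chromen-3-yl 4-hydroxybenzoate (epicatechin 3-O-p-hydroxybenzoate) | O=C(O[C@@H]1Cc2c(O)cc(O)cc2O[C@@H]1c1ccc(O)c(O)c1)c1ccc(O)cc1 | target

**Step count and risks**

Total step count: 10. Longest linear sequence: 9 steps (steps 1, 2, 4, 5, 6, 7, 8, 9, 10, from 1 to 18); step 3 is a one-step side branch.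

Steps most likely to fail:

1. Step 9 (proposed new method). Ionisation may outrun oxonium bridging. That would cause loss of configuration at the benzylic carbon (leakage to the 2,3-trans chroman), E1 loss of a proton with aromatisation to a 2-benzylbenzofuran, or intermolecular Friedel–Crafts capture of the cation by the electron-rich A rings. Alternatively the carboxylate may return only at the benzylic carbon, giving no net reaction. Fallback with known chemistry, setting out from 11 and coming back at 17: 11 is desilylated under buffered conditions (TBAF/AcOH 1:1, THF, −20 °C) so that the phenol is freed without base-induced closure, giving 3,5-bis(benzyloxy)-2-({(2R,3S)-3-[3,4-bis(benzyloxy)phenyl]oxiran-2-yl}methyl)phenol F1. A catalytic acid (PPTS, CH2Cl2, −40 °C) then directs the phenol to the benzylic epoxide carbon with inversion (acid-mediated epoxide–phenol cyclisation to a flavan-3-ol), which should give (2R,3R)-5,7-bis(benzyloxy)-2-[3,4-bis(benzyloxy)phenyl]-3,4-dihydro-2H-chromen-3-ol F2. Acylation of F2 with 12 (Et3N, DMAP, CH2Cl2, 0 °C) gives 17.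

2. Step 7. The Mn-oxo adduct of an electron-rich styrene may collapse stepwise through a radical, which would erode enantioselectivity and leak to the trans-epoxide; the acid-labile epoxide may also open or rearrange during isolation. Fallback setting out from 10 and coming back at 15: the Z-alkene is isomerised (cat. I2, hν, CH2Cl2) to {3,5-bis(benzyloxy)-2-[(2E)-3-(3,4-bis(benzyloxy)phenyl)prop-2-en-1-yl]phenoxy}triisopropylsilane F3. Shi epoxidation of this trans-alkene (D-fructose-derived ketone, Oxone, K2CO3 buffer, MeCN/DMM/H2O, 0 °C) should give [3,5-bis(benzyloxy)-2-({(2R,3R)-3-[3,4-bis(benzyloxy)phenyl]oxiran-2-yl}methyl)phenoxy]triisopropylsilane F4. TBAF (THF, 0 °C; 5-exo-tet opening with inversion at the non-benzylic carbon) then gives the erythro carbinol (R)-[(2S)-4,6-bis(benzyloxy)-2,3-dihydro-1-benzofuran-2-yl][3,4-bis(benzyloxy)phenyl]methanol F5. Mitsunobu esterification of F5 with 4-(benzyloxy)benzoic acid (PPh3, DIAD, toluene, 0 °C) inverts the benzylic carbon and gives 15.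

3. Step 5. The silane may deliver hydride at the aryl-bearing alkyne terminus of the delocalised propargylic cation (allene formation) instead of the hindered benzylic carbon; acid may also cause partial loss of the silyl ether or hydration of the electron-rich aryl alkyne. Fallback setting out from 3 and coming back at 9 (it also makes steps 3 and 4 unnecessary): ethynylmagnesium bromide (THF, −40 °C) adds to 3 to give rac-1-{2,4-bis(benzyloxy)-6-[(triisopropylsilyl)oxy]phenyl}prop-2-yn-1-ol F6. Its ionic hydrogenation (Et3SiH, TFA, CH2Cl2, −40 °C) can only be propargylic, because the allenyl terminus of this cation is unstabilised, and gives [3,5-bis(benzyloxy)-2-(prop-2-yn-1-yl)phenoxy]triisopropylsilane F7. Sonogashira coupling of F7 with 4-iodo-1,2-bis(benzyloxy)benzene (Pd(PPh3)2Cl2, CuI, Et3N, THF, rt) gives 9.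

**Further compounds**

F1 | step 9 | 3,5-bis(benzyloxy)-2-({(2R,3S)-3-[3,4-bis(benzyloxy)phenyl]oxiran-2-yl}methyl)phenol | Oc1cc(OCc2ccccc2)cc(OCc2ccccc2)c1C[C@H]1O[C@H]1c1ccc(OCc2ccccc2)c(OCc2ccccc2)c1
F2 | step 9 | (2R,3R)-5,7-bis(benzyloxy)-2-[3,4-bis(benzyloxy)phenyl]-3,4-dihydro-2H-chromen-3-ol | O[C@@H]1Cc2c(OCc3ccccc3)cc(OCc3ccccc3)cc2O[C@@H]1c1ccc(OCc2ccccc2)c(OCc2ccccc2)c1
F3 | step 7 | {3,5-bis(benzyloxy)-2-[(2E)-3-(3,4-bis(benzyloxy)phenyl)prop-2-en-1-yl]phenoxy}triisopropylsilane | CC(C)[Si](Oc1cc(OCc2ccccc2)cc(OCc2ccccc2)c1C/C=C/c1ccc(OCc2ccccc2)c(OCc2ccccc2)c1)(C(C)C)C(C)C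
F4 | step 7 | [3,5-bis(benzyloxy)-2-({(2R,3R)-3-[3,4-bis(benzyloxy)phenyl]oxiran-2-yl}methyl)phenoxy]triisopropylsilane | CC(C)[Si](Oc1cc(OCc2ccccc2)cc(OCc2ccccc2)c1C[C@H]1O[C@@H]1c1ccc(OCc2ccccc2)c(OCc2ccccc2)c1)(C(C)C)C(C)C
F5 | step 7 | (R)-[(2S)-4,6-bis(benzyloxy)-2,3-dihydro-1-benzofuran-2-yl][3,4-bis(benzyloxy)phenyl]methanol | O[C@H](c1ccc(OCc2ccccc2)c(OCc2ccccc2)c1)[C@@H]1Cc2c(OCc3ccccc3)cc(OCc3ccccc3)cc2O1
F6 | step 5 | rac-1-{2,4-bis(benzyloxy)-6-[(triisopropylsilyl)oxy]phenyl}prop-2-yn-1-ol | CC(C)[Si](Oc1cc(OCc2ccccc2)cc(OCc2ccccc2)c1C(O)C#C)(C(C)C)C(C)C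
F7 | step 5 | [3,5-bis(benzyloxy)-2-(prop-2-yn-1-yl)phenoxy]triisopropylsilane | CC(C)[Si](Oc1cc(OCc2ccccc2)cc(OCc2ccccc2)c1CC#C)(C(C)C)C(C)C
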